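**Retrosynthetic overview**

- The route rests on the C3–C4–C5 unit of the 1,2-dioxolane ring with its two methyl groups and the O1–O2 bridge. This unit is the hydrogen peroxide adduct of pentane-2,4-dione, so only the C3–CH2CO2H and C5–C1′ bonds remain to be made.
- Side chain: C9′=C10′ by Julia–Kocienski olefination with (2E,4E)-hepta-2,4-dienal; C2′–C3′ by cross-metathesis of a C5 allyl group with an oct-7-enyl tetrazolyl sulfone, then diimide reduction.
- Key disconnection: C3–Cα and C5–C1′ in one flask from 3,5-dimethoxy-3,5-dimethyl-1,2-dioxolane, a ketene bis(silyl) acetal and allyltrimethylsilane under a silylated chiral imidodiphosphorimidate. C3 is set by the chiral anion, C5 by the C3 carboxylate arm.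
- Ring order: the dioxolane is the only ring and is closed first (step 1); a lactone bridge closes and reopens inside step 4.

Key step: step 4

Remark: the catalyst enantiomer that leads to the 3R series is assigned by a test reaction.

Remark: the acetate unit is brought in as the ketene bis(trimethylsilyl) acetal, not as a methyl silyl ketene acetal. A silyl ester arm can bridge to C5 and then give up its silyl group to form a neutral lactone. A methyl ester arm would hold C5 as an O-methyl lactonium ion that still accepts a second ketene acetal. The step therefore delivers the free acid and no saponification is needed.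

Remark: the low-molecular-weight peroxides of steps 1 and 2 are handled in solution on small scale.

**Step 1**
Reactants: 1 pentane-2,4-dione; 2 hydrogen peroxide
Product: 3 3,5-dimethyl-1,2-dioxolane-3,5-diol (interconverting cis/trans mixture)
Conditions: 30% aq. H2O2 (1.05 equiv), 0 °C → rt, no catalyst; crystallisation
Reagents that add atoms: none
Why: Uncatalysed addition of H2O2 to both carbonyl groups of the 1,3-diketone (double peroxy-hemiketal formation) closes the five-membered peroxide ring by 5-exo-trig attack of the hydroperoxy group on the second carbonyl, and the adduct should crystallise.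

**Step 2**
Reactants: 3 3,5-dimethyl-1,2-dioxolane-3,5-diol
Product: 4 cis-3,5-dimethoxy-3,5-dimethyl-1,2-dioxolane (meso; the trans isomer forms alongside and is used with it)
Conditions: MeOH, HC(OMe)3 (3 equiv), (±)-camphor-10-sulfonic acid (5 mol%), 0 °C → rt; Et3N quench
Reagents that add atoms: methanol, CO; trimethyl orthoformate, COC(OC)OC
Why: Acid-catalysed exchange of both peroxy-hemiketal OH groups for OMe through the peroxycarbenium ions, driven by removal of water with the orthoformate (hemiketal-to-ketal exchange); the cis/trans ratio does not matter because both ketal carbons are ionised again in step 4.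

**Step 3**
Reactants: 5 trimethylsilyl acetate
Product: 7 1,1-bis(trimethylsilyloxy)ethene, via lithium enolate 6 (not isolated)
Conditions: LiN(iPr)2 (1.05 equiv), THF, −78 °C; Me3SiCl (1.1 equiv), −78 °C → rt; filtration, distillation under reduced pressure at low bath temperature
Reagents that add atoms: chlorotrimethylsilane, C[Si](C)(C)Cl
Why: Deprotonation of the silyl ester and O-silylation of the enolate is the Ainsworth-type synthesis of a ketene bis(silyl) acetal; the reagent is used fresh because it isomerises to the C-silyl ester on heating.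

**Step 4**
Reactants: 4 cis-3,5-dimethoxy-3,5-dimethyl-1,2-dioxolane; 7 1,1-bis(trimethylsilyloxy)ethene; 8 allyltrimethylsilane
Product: 11 2-[(3R,5S)-3,5-dimethyl-5-(prop-2-en-1-yl)-1,2-dioxolan-3-yl]acetic acid, via bridged lactone 9 (not isolated), via trimethylsilyl ester 10 (not isolated)
Conditions: imidodiphosphorimidate HN[P(=NSO2CF3)(O2C20H10Ar2)]2 (Ar = 3,5-(CF3)2C6H3 on the 3,3′-positions of each binaphthyl; 3 mol%, enantiomer giving 11), 7 (1.05 equiv, slow addition), toluene/CH2Cl2, −78 °C; then 8 (3 equiv), −78 → −40 °C; aq. citric acid work-up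
Reagents that add atoms: none
Why: Proposed new method: the acid is silylated in situ by a little of 7, the silylium–imidodiphosphorimidate pair removes one methoxy group of 4 as Me3SiOMe, and the C3 peroxycarbenium ion, held in the pocket of the chiral anion, is attacked by 7 on one face, which sets C3 (R) by catalyst control whichever ketal carbon or ketal diastereomer ionised, because the remaining ketal centre is erased in the next event. The silyl ester arm then captures the C5 peroxycarbenium ion through its carbonyl oxygen (6-exo-trig O–C closure, Me3Si+ returned to the anion) to give the neutral bridged lactone 9, so one molecule of the C,O-dinucleophile consumes both ketal leaving groups and a second C-addition would require reopening of 9, which internal return of the tethered carboxylate should make far less favourable than ionisation of 4 at −78 °C; this bridge is temporary and the product contains no new ring. On warming with 8, silylation of the lactone carbonyl loosens the C5–O bond and the allylsilane attacks C5 anti to the departing carboxylate (inversion, allyl trans to the acetic acid arm, so C5 is set by the C3 arm), and loss of Me3Si+ from the β-silyl cation gives 10 and returns the catalyst. The closest known reaction types are the Lewis-acid substitution of 3-alkoxy-1,2-dioxolanes by silyl ketene acetals and allylsilanes (Mukaiyama-type and Hosomi–Sakurai-type additions to peroxycarbenium ions), chiral-counteranion-directed additions of silyl nucleophiles to cyclic oxocarbenium ions, and lactone formation from ketene bis(silyl) acetals acting as C,O-dinucleophiles; what is new is their combination on a bis-ketal with enantiocontrol at a fully substituted peroxycarbenium carbon. The step needs face selection at C3 (catalyst pocket), a single C-addition of the acetate unit (lactone capping), anti opening at C5 (bridged carboxylate) and exocyclic C–OMe cleavage in preference to ring C–O or O–O cleavage (the methoxy oxygen is the most basic site, and a ring-opened dioxolane recloses).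

**Step 5**
Reactants: 12 8-bromooct-1-ene; 13 1-phenyl-1H-tetrazole-5-thiol
Product: 14 5-(oct-7-en-1-ylsulfanyl)-1-phenyl-1H-tetrazole
Conditions: K2CO3, acetone, rt
Reagents that add atoms: none
Why: SN2 S-alkylation of the soft tetrazolethiolate by the primary bromide (thioether synthesis).

**Step 6**
Reactants: 14 5-(oct-7-en-1-ylsulfanyl)-1-phenyl-1H-tetrazole; 2 hydrogen peroxide
Product: 15 5-(oct-7-en-1-ylsulfonyl)-1-phenyl-1H-tetrazole
Conditions: 30% aq. H2O2 (5 equiv), (NH4)6Mo7O24·4H2O (10 mol%), EtOH, 0 °C → rt
Reagents that add atoms: none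
Why: Molybdate-catalysed oxidation with H2O2 takes the sulfide through the sulfoxide to the sulfone and, unlike a peracid, should not epoxidise the unactivated terminal alkene.

**Step 7**
Reactants: 11 2-[(3R,5S)-3,5-dimethyl-5-(prop-2-en-1-yl)-1,2-dioxolan-3-yl]acetic acid; 15 5-(oct-7-en-1-ylsulfonyl)-1-phenyl-1H-tetrazole
Product: 16 2-[(3R,5S)-3,5-dimethyl-5-[(2E)-9-[(1-phenyl-1H-tetrazol-5-yl)sulfonyl]non-2-en-1-yl]-1,2-dioxolan-3-yl]acetic acid (E/Z mixture)
Conditions: 15 (3 equiv), second-generation Hoveyda–Grubbs catalyst RuCl2(=CH-C6H4-2-OiPr)(H2IMes) (5 mol%), CH2Cl2, 40 °C, argon sparge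
Reagents that add atoms: none
Why: Olefin cross-metathesis between the allyl terminus of 11 and an excess of terminal alkene 15 is driven by loss of ethene, the ruthenium carbene tolerates dialkyl peroxides, free carboxylic acids and sulfones, and the E/Z ratio is irrelevant because the double bond is reduced next.

**Step 8**
Reactants: 16 2-[(3R,5S)-3,5-dimethyl-5-[(2E)-9-[(1-phenyl-1H-tetrazol-5-yl)sulfonyl]non-2-en-1-yl]-1,2-dioxolan-3-yl]acetic acid
Product: 17 2-[(3R,5S)-3,5-dimethyl-5-{9-[(1-phenyl-1H-tetrazol-5-yl)sulfonyl]nonyl}-1,2-dioxolan-3-yl]acetic acid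
Conditions: KO2CN=NCO2K (10 equiv, in portions), AcOH (20 equiv), MeOH/CH2Cl2, 0 °C → rt
Reagents that add atoms: none
Why: Diimide generated from the azodicarboxylate salt and acetic acid delivers H2 to the C=C bond through a concerted cyclic transition state and leaves the O–O bond intact, the classical way to saturate unsaturated peroxides (diimide reduction).

**Step 9**
Reactants: 17 2-[(3R,5S)-3,5-dimethyl-5-{9-[(1-phenyl-1H-tetrazol-5-yl)sulfonyl]nonyl}-1,2-dioxolan-3-yl]acetic acid; 18 (2E,4E)-hepta-2,4-dienal
Product: 20 2-[(3R,5S)-5-[(9E,11E,13E)-hexadeca-9,11,13-trien-1-yl]-3,5-dimethyl-1,2-dioxolan-3-yl]acetic acid, via dipotassium dianion 19 (not isolated)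
Conditions: KN(SiMe3)2 (2.2 equiv), DME/THF, −78 °C, 30 min; then 18 (1.5 equiv), −78 °C → rt; aq. HCl to pH 3–4 at 0 °C
Reagents that add atoms: none
Why: Julia–Kocienski olefination: the first equivalent of base forms the carboxylate, whose α-CH is not deprotonated under these conditions so that E1cB opening of the dioxolane is shut off, the second forms the sulfonyl carbanion, and addition to the aldehyde, Smiles rearrangement and anti elimination of SO2 and phenyltetrazolonate should give the 9E double bond while the 11E,13E diene and the two fully substituted ring stereocentres are untouched.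

**Compound list**

1 | pentane-2,4-dione | CC(=O)CC(C)=O | starting material
2 | hydrogen peroxide | OO | starting material
3 | 3,5-dimethyl-1,2-dioxolane-3,5-diol (cis/trans mixture, cis drawn) | O[C@@]1(C)C[C@@](C)(O)OO1 | intermediate
4 | cis-3,5-dimethoxy-3,5-dimethyl-1,2-dioxolane, (3R,5S), meso (trans isomer present and equally usable) | CO[C@@]1(C)C[C@@](C)(OC)OO1 | intermediate
5 | trimethylsilyl acetate | CC(=O)O[Si](C)(C)C | starting material
6 | lithium 1-(trimethylsilyloxy)ethen-1-olate | [Li+].[O-]C(=C)O[Si](C)(C)C | intermediate (not isolated)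
7 | 1,1-bis(trimethylsilyloxy)ethene | C=C(O[Si](C)(C)C)O[Si](C)(C)C | intermediate
8 | allyltrimethylsilane | C=CC[Si](C)(C)C | starting material
9 | (1S,5R)-1,5-dimethyl-2,6,7-trioxabicyclo[3.2.1]octan-3-one | C[C@@]1(OC(=O)C2)C[C@@]2(C)OO1 | intermediate (not isolated)
10 | trimethylsilyl 2-[(3R,5S)-3,5-dimethyl-5-(prop-2-en-1-yl)-1,2-dioxolan-3-yl]acetate | C=CC[C@@]1(C)C[C@](C)(CC(=O)O[Si](C)(C)C)OO1 | intermediate (not isolated)
11 | 2-[(3R,5S)-3,5-dimethyl-5-(prop-2-en-1-yl)-1,2-dioxolan-3-yl]acetic acid | C=CC[C@@]1(C)C[C@](C)(CC(=O)O)OO1 | intermediate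
12 | 8-bromooct-1-ene | C=CCCCCCCBr | starting material
13 | 1-phenyl-1H-tetrazole-5-thiol | Sc1nnnn1-c1ccccc1 | starting material
14 | 5-(oct-7-en-1-ylsulfanyl)-1-phenyl-1H-tetrazole | C=CCCCCCCSc1nnnn1-c1ccccc1 | intermediate
15 | 5-(oct-7-en-1-ylsulfonyl)-1-phenyl-1H-tetrazole | C=CCCCCCCS(=O)(=O)c1nnnn1-c1ccccc1 | intermediate
16 | 2-[(3R,5S)-3,5-dimethyl-5-[(2E)-9-[(1-phenyl-1H-tetrazol-5-yl)sulfonyl]non-2-en-1-yl]-1,2-dioxolan-3-yl]acetic acid (E/Z mixture, E drawn) | O=S(=O)(CCCCCC/C=C/C[C@@]1(C)C[C@](C)(CC(=O)O)OO1)c2nnnn2-c3ccccc3 | intermediate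
17 | 2-[(3R,5S)-3,5-dimethyl-5-{9-[(1-phenyl-1H-tetrazol-5-yl)sulfonyl]nonyl}-1,2-dioxolan-3-yl]acetic acid | O=S(=O)(CCCCCCCCC[C@@]1(C)C[C@](C)(CC(=O)O)OO1)c2nnnn2-c3ccccc3 | intermediate
18 | (2E,4E)-hepta-2,4-dienal | CC/C=C/C=C/C=O | starting material
19 | dipotassium salt of 17 deprotonated at the carboxyl group and at the carbon α to sulfur | [K+].[K+].O=S(=O)([CH-]CCCCCCCC[C@@]1(C)C[C@](C)(CC(=O)[O-])OO1)c2nnnn2-c3ccccc3 | intermediate (not isolated)
20 | 2-[(3R,5S)-5-[(9E,11E,13E)-hexadeca-9,11,13-trien-1-yl]-3,5-dimethyl-1,2-dioxolan-3-yl]acetic acid | CC/C=C/C=C/C=C/CCCCCCCC[C@@]1(C)C[C@](C)(CC(=O)O)OO1 | target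

**Step count**

Total: 9 steps. Longest linear sequence: 6 steps (1, 2, 4, 7, 8, 9).

**Steps most likely to fail**

Step 4 (bears the label "Proposed new method:"). Face discrimination at the fully substituted C3 peroxycarbenium ion may be weak. The lactone may reopen before the ketene acetal is used up, which would give double C-addition. The peroxide may fragment under the silylium acid, or the anti opening at C5 may erode. The fallback uses known chemistry, sets out from 1 and comes back at 11; it sets the two centres without control and sorts them by separation.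
- Indium-mediated Barbier allylation of 1 with allyl bromide in water should give 4-hydroxy-4-methylhept-6-en-2-one F1.
- 50% H2O2 with catalytic H2SO4 should convert it, as with diacetone alcohol, into 3,5-dimethyl-5-(prop-2-en-1-yl)-1,2-dioxolan-3-ol F2.
- MeOH/HC(OMe)3 with acid should give 3-methoxy-3,5-dimethyl-5-(prop-2-en-1-yl)-1,2-dioxolane F3.
- Substitution with tert-butyl[(1-methoxyethenyl)oxy]dimethylsilane and TiCl4 (or SnCl4) in CH2Cl2 at −78 °C should give the dioxolane acetate as a racemic cis/trans mixture. The trans isomer is separated by chromatography and resolved on a chiral stationary phase to methyl 2-[(3R,5S)-3,5-dimethyl-5-(prop-2-en-1-yl)-1,2-dioxolan-3-yl]acetate F4.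
- LiOH in THF/H2O then gives 11.

Step 9. E selectivity at the new C9′=C10′ bond may erode with a conjugated aldehyde, the dienal may be deprotonated at its γ-position, or the strongly basic carbanion may attack the peroxide. The fallback reverses the polarity (Horner–Wadsworth–Emmons), sets out from 11 and 18 and comes back at 20.
- Cross-metathesis of 11 with oct-7-enal should give 2-[(3R,5S)-3,5-dimethyl-5-[(2E)-9-oxonon-2-en-1-yl]-1,2-dioxolan-3-yl]acetic acid F5, and diimide as in step 8 should give 2-[(3R,5S)-3,5-dimethyl-5-(9-oxononyl)-1,2-dioxolan-3-yl]acetic acid F6.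
- NaBH4 reduces 18 to (2E,4E)-hepta-2,4-dien-1-ol F7, PBr3 gives (2E,4E)-1-bromohepta-2,4-diene F8, and Arbuzov reaction with P(OEt)3 gives diethyl [(2E,4E)-hepta-2,4-dien-1-yl]phosphonate F9.
- The lithiated phosphonate (LiN(SiMe3)2, THF, −78 °C, 2.2 equiv, the first equivalent forming the carboxylate of F6) condenses with F6 to give 20. The delocalised phosphonate anion is much less basic than the sulfonyl carbanion.

Step 2. Under acid the peroxy hemiketal may equilibrate with its open hydroperoxy ketone form, so that H2O2 is released, the diketone is trapped as its enol ether and oligomeric peroxides form. The fallback sets out from 3 and comes back at 11. Neutral O-silylation of 3 with N,O-bis(trimethylsilyl)acetamide in CH2Cl2 never ionises the ketal carbons and should give cis-3,5-dimethyl-3,5-bis(trimethylsilyloxy)-1,2-dioxolane F10. This is used in step 4 in place of 4, with hexamethyldisiloxane as the leaving group, since silyl ethers of hemiketals are ionised by silyl Lewis acids in the same way as methyl ketals.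

**Further compounds**

F1 | step 4 | 4-hydroxy-4-methylhept-6-en-2-one (racemic) | CC(=O)CC(C)(O)CC=C
F2 | step 4 | 3,5-dimethyl-5-(prop-2-en-1-yl)-1,2-dioxolan-3-ol (racemic diastereomer mixture) | C=CCC1(C)CC(C)(O)OO1
F3 | step 4 | 3-methoxy-3,5-dimethyl-5-(prop-2-en-1-yl)-1,2-dioxolane (racemic diastereomer mixture) | C=CCC1(C)CC(C)(OC)OO1
F4 | step 4 | methyl 2-[(3R,5S)-3,5-dimethyl-5-(prop-2-en-1-yl)-1,2-dioxolan-3-yl]acetate (formed as the racemic trans isomer, then resolved) | C=CC[C@@]1(C)C[C@](C)(CC(=O)OC)OO1
F5 | step 9 | 2-[(3R,5S)-3,5-dimethyl-5-[(2E)-9-oxonon-2-en-1-yl]-1,2-dioxolan-3-yl]acetic acid (E/Z mixture, E drawn) | O=CCCCCC/C=C/C[C@@]1(C)C[C@](C)(CC(=O)O)OO1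
F6 | step 9 | 2-[(3R,5S)-3,5-dimethyl-5-(9-oxononyl)-1,2-dioxolan-3-yl]acetic acid | O=CCCCCCCCC[C@@]1(C)C[C@](C)(CC(=O)O)OO1
F7 | step 9 | (2E,4E)-hepta-2,4-dien-1-ol | CC/C=C/C=C/CO
F8 | step 9 | (2E,4E)-1-bromohepta-2,4-diene | CC/C=C/C=C/CBr
F9 | step 9 | diethyl [(2E,4E)-hepta-2,4-dien-1-yl]phosphonate | CC/C=C/C=C/CP(=O)(OCC)OCC
F10 | step 2 | cis-3,5-dimethyl-3,5-bis(trimethylsilyloxy)-1,2-dioxolane (trans isomer equally usable) | C[Si](C)(C)O[C@@]1(C)C[C@@](C)(O[Si](C)(C)C)OO1
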